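**Retrosynthetic overview**

- The target is reached by chelation-directed cleavage of the 5-O-methyl ether and the tert-butyl ester of a cis-2,3-dimethylchromanone ester.
- The chromanone ring (formed last) comes from an alkaloid-catalysed oxa-Michael closure of an o-hydroxyaryl tigloyl ketone, itself made by ortho-acylation of a phenol.
- Key disconnection, aryl–C3' bond: the arene is brought in as an electrophile (a prenylated 2,6-dimethoxybenzoquinone carbonyl) and the acid chain as a chiral NHC homoenolate of (E)-oct-2-enal. The spiro-γ-lactone that results is reductively aromatised.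
- The quinone comes from radical prenylation of 2,6-dimethoxy-1,4-benzoquinone.
- Ring order: spiro-γ-lactone (transient) → benzene ring (by aromatisation) → dihydropyranone ring of the chromanone.

Assumption: the sense of induction stated for quinidine in step 5 is taken by analogy with its closest precedents; if it gives the antipodal sense, its pseudo-enantiomer is used instead. The triazolium salt enantiomer in step 2 is the one that gives the configuration drawn.

**Route**

Step 1
Reactants: 1 2,6-dimethoxy-1,4-benzoquinone; 2 4-methylpent-3-enoic acid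
Product: 3 2,6-dimethoxy-3-(3-methylbut-2-en-1-yl)-1,4-benzoquinone
Conditions: AgNO3 (0.2 equiv), (NH4)2S2O8 (1.3 equiv), MeCN/H2O 1:1, 65 °C, quinone in slight excess
Reagents that add atoms: none
Why: Jacobsen–Torssell (Minisci-type) decarboxylative radical alkylation, in which the prenyl radical from 2 adds through its unhindered CH2 end to one of the two equivalent C–H carbons of the quinone and the adduct is re-oxidised, so the prenyl group ends up between a methoxy carbon and a carbonyl as needed; no stereocentre.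

Step 2
Reactants: 3 2,6-dimethoxy-3-(3-methylbut-2-en-1-yl)-1,4-benzoquinone; 4 (E)-oct-2-enal
Product: 6 (3R)-3-[4-hydroxy-2,6-dimethoxy-3-(3-methylbut-2-en-1-yl)phenyl]octanoic acid, via spirolactone dienone 5 (not isolated)
Conditions: N-mesityl cis-aminoindanol-derived triazolium chloride (10 mol%; the enantiomer that gives the (3R)-acid), DBU (10 mol%), Mg(OtBu)2 (10 mol%), THF, 0 °C to rt; then AcOH, Zn dust, rt
Reagents that add atoms: none
Why: Proposed new method: the chiral NHC turns enal 4 into a Breslow homoenolate whose β-carbon (normally electrophilic) adds 1,2 to the Mg-chelated C1 carbonyl of 3 (the one flanked by both OMe groups and not a vinylogous ester), the tertiary alkoxide then acylates the acyl azolium to close spiro-γ-lactone 5 and release the catalyst, and the aminoindanol backbone shields one face so that bonding occurs on the Re face of Cβ and sets (R); both spiro epimers converge because Zn/AcOH reductive cleavage of the γ-acyloxy dienone (known reductive aromatisation of p-quinol esters) destroys the spiro centre without touching the benzylic one; the closest known reaction type is the NHC/Lewis-acid homoenolate annulation of enals with isatins, 1,2-diones and activated ketones to spiro-γ-butyrolactones.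

Step 3
Reactants: 6 (3R)-3-[4-hydroxy-2,6-dimethoxy-3-(3-methylbut-2-en-1-yl)phenyl]octanoic acid
Product: 7 tert-butyl (3R)-3-[4-hydroxy-2,6-dimethoxy-3-(3-methylbut-2-en-1-yl)phenyl]octanoate
Conditions: tert-butyl 2,2,2-trichloroacetimidate (2 equiv), CH2Cl2/cyclohexane, rt
Reagents that add atoms: tert-butyl 2,2,2-trichloroacetimidate, CC(C)(C)OC(=N)C(Cl)(Cl)Cl
Why: Acid-selective O-tert-butylation by the trichloroacetimidate (self-catalysed by the carboxylic acid, so the phenol and the prenyl alkene are untouched) masks the acid for the next two steps; the stereocentre is not involved.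

Step 4
Reactants: 7 tert-butyl (3R)-3-[4-hydroxy-2,6-dimethoxy-3-(3-methylbut-2-en-1-yl)phenyl]octanoate; 8 (E)-2-methylbut-2-enoyl chloride (tigloyl chloride)
Product: 10 tert-butyl (3R)-3-[4-hydroxy-2,6-dimethoxy-5-[(E)-2-methylbut-2-enoyl]-3-(3-methylbut-2-en-1-yl)phenyl]octanoate, via bromomagnesium phenoxide 9 (not isolated)
Conditions: EtMgBr (1.0 equiv), Et2O/toluene, 0 °C; then 8 (1.1 equiv), toluene, 0 °C to rt; cold aq. NH4Cl
Reagents that add atoms: none
Why: Metal-template ortho-acylation (Friedel–Crafts acylation of a bromomagnesium phenoxide) delivers the acyl chloride through the Mg chelate to the only free ortho carbon, without the strong Lewis acids that would cyclise the ortho-prenyl phenol; no new stereocentre.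

Step 5
Reactants: 10 tert-butyl (3R)-3-[4-hydroxy-2,6-dimethoxy-5-[(E)-2-methylbut-2-enoyl]-3-(3-methylbut-2-en-1-yl)phenyl]octanoate
Product: 11 tert-butyl (3R)-3-[(2S,3R)-5,7-dimethoxy-2,3-dimethyl-8-(3-methylbut-2-en-1-yl)-4-oxo-3,4-dihydro-2H-chromen-6-yl]octanoate
Conditions: quinidine (0.2 equiv), chlorobenzene, 15 °C
Reagents that add atoms: none
Why: Cinchona-alkaloid-catalysed asymmetric intramolecular oxa-Michael addition, in which quinidine (pseudo-enantiomer of the quinine that gives the (2R) series of 2,3-dimethylchromanones) directs phenol attack to set C2 as (S), and kinetic protonation of the enol anti to the new C2 methyl gives the cis (3R) isomer under non-epimerising conditions.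

Step 6
Reactants: 11 tert-butyl (3R)-3-[(2S,3R)-5,7-dimethoxy-2,3-dimethyl-8-(3-methylbut-2-en-1-yl)-4-oxo-3,4-dihydro-2H-chromen-6-yl]octanoate
Product: 12 (3R)-3-[(2S,3R)-5-hydroxy-7-methoxy-2,3-dimethyl-8-(3-methylbut-2-en-1-yl)-4-oxo-3,4-dihydro-2H-chromen-6-yl]octanoic acid (target)
Conditions: BCl3 (4 equiv), CH2Cl2, −78 to 0 °C; cold pH 7 buffer
Reagents that add atoms: none
Why: Chelation-controlled Lewis-acid ether cleavage, in which boron bound to the C4 carbonyl removes only the peri 5-OMe (the 7-OMe is not chelated) and also ionises the tert-butyl ester, while the cold acidic medium avoids the base-mediated C3 epimerisation or ring opening of the cis-chromanone.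

**Compound list**

1 | 2,6-dimethoxy-1,4-benzoquinone | COC1=CC(=O)C=C(OC)C1=O | starting material
2 | 4-methylpent-3-enoic acid | CC(C)=CCC(=O)O | starting material
3 | 2,6-dimethoxy-3-(3-methylbut-2-en-1-yl)-1,4-benzoquinone | COC1=CC(=O)C(CC=C(C)C)=C(OC)C1=O | intermediate
4 | (E)-oct-2-enal | CCCCC/C=C/C=O | starting material
5 | (4R)-6,10-dimethoxy-7-(3-methylbut-2-en-1-yl)-4-pentyl-1-oxaspiro[4.5]deca-6,9-diene-2,8-dione (both spiro epimers) | CCCCC[C@@H]1CC(=O)OC12C(OC)=C(CC=C(C)C)C(=O)C=C2OC | intermediate (not isolated)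
6 | (3R)-3-[4-hydroxy-2,6-dimethoxy-3-(3-methylbut-2-en-1-yl)phenyl]octanoic acid | CCCCC[C@H](CC(=O)O)c1c(OC)cc(O)c(CC=C(C)C)c1OC | intermediate
7 | tert-butyl (3R)-3-[4-hydroxy-2,6-dimethoxy-3-(3-methylbut-2-en-1-yl)phenyl]octanoate | CCCCC[C@H](CC(=O)OC(C)(C)C)c1c(OC)cc(O)c(CC=C(C)C)c1OC | intermediate
8 | (E)-2-methylbut-2-enoyl chloride (tigloyl chloride) | C/C=C(\C)C(=O)Cl | starting material
9 | bromomagnesium phenoxide of 7 | CCCCC[C@H](CC(=O)OC(C)(C)C)c1c(OC)cc(O[Mg]Br)c(CC=C(C)C)c1OC | intermediate (not isolated)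
10 | tert-butyl (3R)-3-[4-hydroxy-2,6-dimethoxy-5-[(E)-2-methylbut-2-enoyl]-3-(3-methylbut-2-en-1-yl)phenyl]octanoate | CCCCC[C@H](CC(=O)OC(C)(C)C)c1c(OC)c(C(=O)/C(C)=C/C)c(O)c(CC=C(C)C)c1OC | intermediate
11 | tert-butyl (3R)-3-[(2S,3R)-5,7-dimethoxy-2,3-dimethyl-8-(3-methylbut-2-en-1-yl)-4-oxo-3,4-dihydro-2H-chromen-6-yl]octanoate | CCCCC[C@H](CC(=O)OC(C)(C)C)c1c(OC)c2c(c(CC=C(C)C)c1OC)O[C@@H](C)[C@@H](C)C2=O | intermediate
12 | (3R)-3-[(2S,3R)-5-hydroxy-7-methoxy-2,3-dimethyl-8-(3-methylbut-2-en-1-yl)-4-oxo-3,4-dihydro-2H-chromen-6-yl]octanoic acid | CCCCC[C@H](CC(=O)O)c1c(O)c2c(c(CC=C(C)C)c1OC)O[C@@H](C)[C@@H](C)C2=O | target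

**Step count and risks**

Total step count: 6. Longest linear sequence: 6 steps (1 to 12). The three steps most likely to fail are steps 2, 4 and 6.

Step 2 is the main risk. The quinone may oxidise the Breslow intermediate (redox esterification), bind the carbene, or, as a prenylquinone, tautomerise under base, instead of accepting the homoenolate at its carbonyl. The fallback sets out from 3 and comes back at 5. Methyl oct-2-ynoate is hydroiodinated (NaI, AcOH, 115 °C) to methyl (Z)-3-iodooct-2-enoate F1. Iodine–magnesium exchange (i-PrMgCl·LiCl, THF, −40 °C) gives methyl (Z)-3-(chloromagnesio)oct-2-enoate F2, a stoichiometric β-acyl vinyl anion. F2 adds to the same carbonyl of 3 (LaCl3·2LiCl, −40 °C) and the alkoxide closes onto the ester to give 6,10-dimethoxy-7-(3-methylbut-2-en-1-yl)-4-pentyl-1-oxaspiro[4.5]deca-3,6,9-triene-2,8-dione F3. A CuH-catalysed asymmetric conjugate reduction (Cu(OAc)2, the DTBM-SEGPHOS antipode that gives 4R, PMHS, t-BuOH, toluene) then sets the C4 centre and delivers 5, which goes on to 6 with Zn/AcOH as before.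

Step 4 may give the aryl tiglate (O-acylation) or let the magnesium phenoxide of the product cyclise to racemic chromanone. The fallback sets out from 7 and comes back at 10. Ortho-formylation (MgCl2, Et3N, paraformaldehyde, MeCN, reflux) gives tert-butyl (3R)-3-[5-formyl-4-hydroxy-2,6-dimethoxy-3-(3-methylbut-2-en-1-yl)phenyl]octanoate F4. Addition of (E)-but-2-en-2-yllithium (from (E)-2-bromobut-2-ene and t-BuLi, 2.2 equiv, THF, −78 °C) gives tert-butyl (3R)-3-[4-hydroxy-5-[(E)-1-hydroxy-2-methylbut-2-en-1-yl]-2,6-dimethoxy-3-(3-methylbut-2-en-1-yl)phenyl]octanoate F5. MnO2 in CH2Cl2 oxidises F5 to 10.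

Step 6 may epimerise C3 to the trans chromanone, add HCl to the prenyl group, or close the 5-OH onto the acid. The fallback sets out from 10 and comes back at 12, and moves the Lewis-acid step ahead of ring closure, where no epimerisable centre exists yet. BCl3 (CH2Cl2, −78 to 0 °C) on 10 gives (3R)-3-[2,4-dihydroxy-6-methoxy-3-[(E)-2-methylbut-2-enoyl]-5-(3-methylbut-2-en-1-yl)phenyl]octanoic acid F6. DCC in CH2Cl2 closes the acid onto the only hydroxyl it can reach, giving (4R)-7-hydroxy-5-methoxy-8-[(E)-2-methylbut-2-enoyl]-6-(3-methylbut-2-en-1-yl)-4-pentyl-3,4-dihydro-2H-chromen-2-one F7, which leaves a single free phenol. The quinidine oxa-Michael closure of step 5 then gives (4R,8S,9R)-5-methoxy-8,9-dimethyl-6-(3-methylbut-2-en-1-yl)-4-pentyl-3,4,8,9-tetrahydro-2H,10H-pyrano[2,3-f]chromene-2,10-dione F8. A brief treatment with LiOH (THF/H2O, 0 °C) opens the activated aryl lactone faster than the ketone enolises and gives 12.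

**Further compounds**

F1 | step 2 | methyl (Z)-3-iodooct-2-enoate | CCCCC/C(I)=C/C(=O)OC
F2 | step 2 | methyl (Z)-3-(chloromagnesio)oct-2-enoate | CCCCC/C([Mg]Cl)=C/C(=O)OC
F3 | step 2 | 6,10-dimethoxy-7-(3-methylbut-2-en-1-yl)-4-pentyl-1-oxaspiro[4.5]deca-3,6,9-triene-2,8-dione (racemic at the spiro carbon) | CCCCCC1=CC(=O)OC12C(OC)=C(CC=C(C)C)C(=O)C=C2OC
F4 | step 4 | tert-butyl (3R)-3-[5-formyl-4-hydroxy-2,6-dimethoxy-3-(3-methylbut-2-en-1-yl)phenyl]octanoate | CCCCC[C@H](CC(=O)OC(C)(C)C)c1c(OC)c(C=O)c(O)c(CC=C(C)C)c1OC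
F5 | step 4 | tert-butyl (3R)-3-[4-hydroxy-5-[(E)-1-hydroxy-2-methylbut-2-en-1-yl]-2,6-dimethoxy-3-(3-methylbut-2-en-1-yl)phenyl]octanoate (both carbinol epimers) | CCCCC[C@H](CC(=O)OC(C)(C)C)c1c(OC)c(C(O)/C(C)=C/C)c(O)c(CC=C(C)C)c1OC
F6 | step 6 | (3R)-3-[2,4-dihydroxy-6-methoxy-3-[(E)-2-methylbut-2-enoyl]-5-(3-methylbut-2-en-1-yl)phenyl]octanoic acid | CCCCC[C@H](CC(=O)O)c1c(O)c(C(=O)/C(C)=C/C)c(O)c(CC=C(C)C)c1OC
F7 | step 6 | (4R)-7-hydroxy-5-methoxy-8-[(E)-2-methylbut-2-enoyl]-6-(3-methylbut-2-en-1-yl)-4-pentyl-3,4-dihydro-2H-chromen-2-one | CCCCC[C@@H]1CC(=O)Oc2c1c(OC)c(CC=C(C)C)c(O)c2C(=O)/C(C)=C/C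
F8 | step 6 | (4R,8S,9R)-5-methoxy-8,9-dimethyl-6-(3-methylbut-2-en-1-yl)-4-pentyl-3,4,8,9-tetrahydro-2H,10H-pyrano[2,3-f]chromene-2,10-dione | CCCCC[C@@H]1CC(=O)Oc2c1c(OC)c(CC=C(C)C)c1O[C@@H](C)[C@@H](C)C(=O)c12
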